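**Retrosynthetic overview**
- Last bond: the senecioate ester C–O, made by acylating the free α-hydroxy ketone with 3-methylbut-2-enoyl chloride.
- Only ring built: the pyranone of the coumarin, closed late (O1–C2 lactonisation after a Z-selective C3=C4 olefination of a salicylaldehyde derivative). The benzene ring is bought.
- Aryl ketone bond C8–C1': directed ortho-lithiation of MOM/acetal-protected 2-hydroxy-4-methoxybenzaldehyde, added to an O-silyl α-hydroxy Weinreb amide.
- Stereocentre: ketoreductase reduction of ethyl 3-methyl-2-oxobutanoate to the (R)-hydroxy ester. The target centre is (R) by CIP analysis of the given SMILES and is carried through unchanged.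

Assumption: the (R)-selective ketoreductase is picked from a commercial screening panel (≥99% ee required); enzyme identity and ee are to be confirmed experimentally.

**Step 1**
Reactants: 1 ethyl 3-methyl-2-oxobutanoate
Product: 2 ethyl (2R)-2-hydroxy-3-methylbutanoate
Conditions: (R)-selective ketoreductase (KRED), NADP+ (cat.), iPrOH (10% v/v), phosphate buffer pH 7.0, 30 °C
Reagents that add atoms: none
Why: Biocatalytic asymmetric ketone reduction in which the ketoreductase delivers hydride from NADPH (recycled from isopropanol) to the Si face of the activated α-keto ester, setting C2 as R.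

**Step 2**
Reactants: 2 ethyl (2R)-2-hydroxy-3-methylbutanoate
Product: 3 (2R)-2-hydroxy-N-methoxy-N,3-dimethylbutanamide
Conditions: MeNHOMe·HCl, iPrMgCl, THF, −20 → 0 °C
Reagents that add atoms: N,O-dimethylhydroxylamine hydrochloride, CNOC.Cl
Why: Weinreb amide formation by aminolysis of the ester with the chloromagnesium amide; the substrate reacts as its magnesium alkoxide and is not enolised at this temperature, so the R centre is kept.

**Step 3**
Reactants: 3 (2R)-2-hydroxy-N-methoxy-N,3-dimethylbutanamide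
Product: 4 (2R)-2-{[tert-butyl(dimethyl)silyl]oxy}-N-methoxy-N,3-dimethylbutanamide
Conditions: TBSOTf, 2,6-lutidine, CH2Cl2, 0 °C
Reagents that add atoms: tert-butyldimethylsilyl trifluoromethanesulfonate, CC(C)(C)[Si](C)(C)OS(=O)(=O)C(F)(F)F
Why: O-silylation with the reactive silyl triflate protects the hindered secondary alcohol against the aryllithium without touching the stereocentre.

**Step 4**
Reactants: 5 2-hydroxy-4-methoxybenzaldehyde
Product: 6 4-methoxy-2-(methoxymethoxy)benzaldehyde
Conditions: MOMCl, iPr2NEt, CH2Cl2, 0 °C → rt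
Reagents that add atoms: chloromethyl methyl ether, COCCl
Why: O-alkylation of the phenol (MOM protection) masks the acidic OH and installs a strong ortho-directing group for the later lithiation.

**Step 5**
Reactants: 6 4-methoxy-2-(methoxymethoxy)benzaldehyde
Product: 7 1-(dimethoxymethyl)-4-methoxy-2-(methoxymethoxy)benzene
Conditions: HC(OMe)3, PPTS (cat.), MeOH, rt; then Et3N
Reagents that add atoms: trimethyl orthoformate, COC(OC)OC
Why: Mild acid-catalysed acetalisation driven by the orthoformate protects the aldehyde from n-BuLi; the weak acid leaves the aryl MOM ether intact.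

**Step 6**
Reactants: 7 1-(dimethoxymethyl)-4-methoxy-2-(methoxymethoxy)benzene; 4 (2R)-2-{[tert-butyl(dimethyl)silyl]oxy}-N-methoxy-N,3-dimethylbutanamide
Product: 10 3-[(2R)-2-{[tert-butyl(dimethyl)silyl]oxy}-3-methylbutanoyl]-4-methoxy-2-(methoxymethoxy)benzaldehyde, via aryllithium 8 (not isolated), via acetal ketone 9 (not isolated)
Conditions: n-BuLi, TMEDA, THF, 0 °C; then 4, −78 → 0 °C; then 1 M aq. HCl, THF, 0 °C, 15 min
Reagents that add atoms: water, O
Why: Directed ortho-metalation at the position flanked by OMOM and OMe, then Weinreb ketone synthesis (the chelated tetrahedral intermediate prevents over-addition and enolisation, so the R centre is retained), then acetal hydrolysis on the acidic work-up.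

**Step 7**
Reactants: 10 3-[(2R)-2-{[tert-butyl(dimethyl)silyl]oxy}-3-methylbutanoyl]-4-methoxy-2-(methoxymethoxy)benzaldehyde; 11 methyl 2-[bis(2,2,2-trifluoroethoxy)phosphoryl]acetate
Product: 13 methyl (2Z)-3-{3-[(2R)-2-{[tert-butyl(dimethyl)silyl]oxy}-3-methylbutanoyl]-4-methoxy-2-(methoxymethoxy)phenyl}prop-2-enoate, via potassium phosphonate carbanion 12 (not isolated)
Conditions: 11, KHMDS, 18-crown-6, THF, −78 °C; then 10, −78 °C
Reagents that add atoms: none
Why: Still–Gennari Z-selective Horner–Wadsworth–Emmons olefination of the aldehyde; the weakly basic stabilised anion at −78 °C leaves the hindered ketone and its α-stereocentre alone.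

**Step 8**
Reactants: 13 methyl (2Z)-3-{3-[(2R)-2-{[tert-butyl(dimethyl)silyl]oxy}-3-methylbutanoyl]-4-methoxy-2-(methoxymethoxy)phenyl}prop-2-enoate
Product: 15 8-[(2R)-2-{[tert-butyl(dimethyl)silyl]oxy}-3-methylbutanoyl]-7-methoxy-2H-chromen-2-one, via free phenol Z-cinnamate 14 (not isolated)
Conditions: TFA, CH2Cl2, 0 °C → rt; aq. NaHCO3 work-up
Reagents that add atoms: none
Why: Acidolysis of the aryl MOM ether frees a phenol held cis to the ester, which lactonises at once to close the coumarin pyranone ring; any material that also loses TBS converges in step 9.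

**Step 9**
Reactants: 15 8-[(2R)-2-{[tert-butyl(dimethyl)silyl]oxy}-3-methylbutanoyl]-7-methoxy-2H-chromen-2-one
Product: 16 8-[(2R)-2-hydroxy-3-methylbutanoyl]-7-methoxy-2H-chromen-2-one
Conditions: HF·pyridine, pyridine, THF, 0 °C → rt
Reagents that add atoms: none
Why: Fluoride-driven desilylation under buffered, non-basic conditions frees the α-ketol without epimerisation, ketol isomerisation or lactone opening.

**Step 10**
Reactants: 16 8-[(2R)-2-hydroxy-3-methylbutanoyl]-7-methoxy-2H-chromen-2-one; 17 3-methylbut-2-enoyl chloride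
Product: 18 (2R)-1-(7-methoxy-2-oxo-2H-chromen-8-yl)-3-methyl-1-oxobutan-2-yl 3-methylbut-2-enoate
Conditions: pyridine, DMAP (cat.), CH2Cl2, 0 °C
Reagents that add atoms: none
Why: O-acylation through the acylpyridinium (nucleophilic catalysis) with only a weak base present; no bond at the stereocentre is broken, so the R configuration is retained.

**Compound list**
1 | ethyl 3-methyl-2-oxobutanoate | CCOC(=O)C(=O)C(C)C | starting material
2 | ethyl (2R)-2-hydroxy-3-methylbutanoate | CCOC(=O)[C@H](O)C(C)C | intermediate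
3 | (2R)-2-hydroxy-N-methoxy-N,3-dimethylbutanamide | CON(C)C(=O)[C@H](O)C(C)C | intermediate
4 | (2R)-2-{[tert-butyl(dimethyl)silyl]oxy}-N-methoxy-N,3-dimethylbutanamide | CON(C)C(=O)[C@H](O[Si](C)(C)C(C)(C)C)C(C)C | intermediate
5 | 2-hydroxy-4-methoxybenzaldehyde | COc1ccc(C=O)c(O)c1 | starting material
6 | 4-methoxy-2-(methoxymethoxy)benzaldehyde | COCOc1cc(OC)ccc1C=O | intermediate
7 | 1-(dimethoxymethyl)-4-methoxy-2-(methoxymethoxy)benzene | COCOc1cc(OC)ccc1C(OC)OC | intermediate
8 | [3-(dimethoxymethyl)-6-methoxy-2-(methoxymethoxy)phenyl]lithium (formed in the flask) | [Li]c1c(OC)ccc(C(OC)OC)c1OCOC | intermediate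
9 | (2R)-2-{[tert-butyl(dimethyl)silyl]oxy}-1-[3-(dimethoxymethyl)-6-methoxy-2-(methoxymethoxy)phenyl]-3-methylbutan-1-one (formed in the flask) | COCOc1c(C(OC)OC)ccc(OC)c1C(=O)[C@H](O[Si](C)(C)C(C)(C)C)C(C)C | intermediate
10 | 3-[(2R)-2-{[tert-butyl(dimethyl)silyl]oxy}-3-methylbutanoyl]-4-methoxy-2-(methoxymethoxy)benzaldehyde | COCOc1c(C=O)ccc(OC)c1C(=O)[C@H](O[Si](C)(C)C(C)(C)C)C(C)C | intermediate
11 | methyl 2-[bis(2,2,2-trifluoroethoxy)phosphoryl]acetate | COC(=O)CP(=O)(OCC(F)(F)F)OCC(F)(F)F | starting material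
12 | potassium salt of the carbanion of 11 (formed in the flask) | COC(=O)[CH-]P(=O)(OCC(F)(F)F)OCC(F)(F)F.[K+] | intermediate
13 | methyl (2Z)-3-{3-[(2R)-2-{[tert-butyl(dimethyl)silyl]oxy}-3-methylbutanoyl]-4-methoxy-2-(methoxymethoxy)phenyl}prop-2-enoate | COC(=O)/C=C\c1ccc(OC)c(C(=O)[C@H](O[Si](C)(C)C(C)(C)C)C(C)C)c1OCOC | intermediate
14 | methyl (2Z)-3-{3-[(2R)-2-{[tert-butyl(dimethyl)silyl]oxy}-3-methylbutanoyl]-2-hydroxy-4-methoxyphenyl}prop-2-enoate (formed in the flask) | COC(=O)/C=C\c1ccc(OC)c(C(=O)[C@H](O[Si](C)(C)C(C)(C)C)C(C)C)c1O | intermediate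
15 | 8-[(2R)-2-{[tert-butyl(dimethyl)silyl]oxy}-3-methylbutanoyl]-7-methoxy-2H-chromen-2-one | COc1ccc2ccc(=O)oc2c1C(=O)[C@H](O[Si](C)(C)C(C)(C)C)C(C)C | intermediate
16 | 8-[(2R)-2-hydroxy-3-methylbutanoyl]-7-methoxy-2H-chromen-2-one | COc1ccc2ccc(=O)oc2c1C(=O)[C@H](O)C(C)C | intermediate
17 | 3-methylbut-2-enoyl chloride | CC(C)=CC(=O)Cl | starting material
18 | (2R)-1-(7-methoxy-2-oxo-2H-chromen-8-yl)-3-methyl-1-oxobutan-2-yl 3-methylbut-2-enoate | COc1ccc2ccc(=O)oc2c1C(=O)[C@H](OC(=O)C=C(C)C)C(C)C | target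

**Totals**
Total step count: 10. Longest linear sequence: 8 steps (1 → 18 through steps 1, 2, 3, 6, 7, 8, 9, 10); the aryl branch 5 → 7 (steps 4, 5) joins at step 6.

**Three steps most likely to fail**

Step 6. The di-ortho-substituted aryllithium 8 may add slowly to the hindered amide 4, or act as a base and cleave the N–OMe group. The fallback sets out from 4: DIBAL-H in THF at −78 °C reduces it to (2R)-2-{[tert-butyl(dimethyl)silyl]oxy}-3-methylbutanal F1, a far better electrophile. F1 is added at −78 °C to aryllithium 8 (made from 7 as before) to give (2R)-2-{[tert-butyl(dimethyl)silyl]oxy}-1-[3-(dimethoxymethyl)-6-methoxy-2-(methoxymethoxy)phenyl]-3-methylbutan-1-ol F2 as a mixture of carbinol epimers, which does not matter. Dess–Martin periodinane with NaHCO3 in CH2Cl2 oxidises F2 and the route is rejoined at 9, which the same dilute acid converts to 10.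

Step 7. Z-selectivity or conversion may be poor at the ortho-substituted aldehyde, and only the Z-ester lactonises in step 8. The fallback sets out from 10: TFA in CH2Cl2 at 0 °C removes the MOM group to give 3-[(2R)-2-{[tert-butyl(dimethyl)silyl]oxy}-3-methylbutanoyl]-2-hydroxy-4-methoxybenzaldehyde F3. (Triphenylphosphoranylidene)ketene in toluene at 80 °C adds the phenol to give 2-[(2R)-2-{[tert-butyl(dimethyl)silyl]oxy}-3-methylbutanoyl]-6-formyl-3-methoxyphenyl (triphenyl-λ5-phosphanylidene)acetate F4. F4 closes by intramolecular Wittig reaction onto the ortho aldehyde, where only the cis ring alkene can form, and the route is rejoined at 15.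

Step 10. The acid chloride can form a vinylketene and give the deconjugated 3-methylbut-3-enoate, and the hindered hydroxyl may react slowly. The fallback sets out from 16: acryloyl chloride with iPr2NEt in CH2Cl2 at −20 °C gives (2R)-1-(7-methoxy-2-oxo-2H-chromen-8-yl)-3-methyl-1-oxobutan-2-yl prop-2-enoate F5, which has no γ-hydrogens and so no ketene pathway. Cross-metathesis of F5 with excess 2-methylbut-2-ene (Grubbs second-generation catalyst, CH2Cl2, 40 °C) builds the trisubstituted enoate and arrives at 18.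

**Further compounds**
F1 | step 6 | (2R)-2-{[tert-butyl(dimethyl)silyl]oxy}-3-methylbutanal | O=C[C@H](O[Si](C)(C)C(C)(C)C)C(C)C
F2 | step 6 | (2R)-2-{[tert-butyl(dimethyl)silyl]oxy}-1-[3-(dimethoxymethyl)-6-methoxy-2-(methoxymethoxy)phenyl]-3-methylbutan-1-ol (C1 epimers) | COCOc1c(C(OC)OC)ccc(OC)c1C(O)[C@H](O[Si](C)(C)C(C)(C)C)C(C)C
F3 | step 7 | 3-[(2R)-2-{[tert-butyl(dimethyl)silyl]oxy}-3-methylbutanoyl]-2-hydroxy-4-methoxybenzaldehyde | COc1ccc(C=O)c(O)c1C(=O)[C@H](O[Si](C)(C)C(C)(C)C)C(C)C
F4 | step 7 | 2-[(2R)-2-{[tert-butyl(dimethyl)silyl]oxy}-3-methylbutanoyl]-6-formyl-3-methoxyphenyl (triphenyl-λ5-phosphanylidene)acetate | COc1ccc(C=O)c(OC(=O)C=P(c2ccccc2)(c2ccccc2)c2ccccc2)c1C(=O)[C@H](O[Si](C)(C)C(C)(C)C)C(C)C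
F5 | step 10 | (2R)-1-(7-methoxy-2-oxo-2H-chromen-8-yl)-3-methyl-1-oxobutan-2-yl prop-2-enoate | COc1ccc2ccc(=O)oc2c1C(=O)[C@H](OC(=O)C=C)C(C)C
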